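(The numbers are invented; no experiment stands behind them.)

By the time you read this I had set out the flasks below, and this note covers what I expected to find in them.

in all of them: time 1.0 min
- Sunday's: L 0.0050 M (fed, over 40 s); G 2.50 mM; temperature 40 °C; all else is in the flask from the start; the feed brings no volume worth counting
- Thursday's: L 0.0050 M; G 2.50 mM; temperature 40 °C; everything together at the start
- Saturday's: L 0.0050 M; G 2.50 mM (fed, over 40 s); temperature 40 °C; all else is in the flask from the start; the feed brings no volume worth counting
- Monday's: L 0.0050 M (fed, over 40 s); G 2.50 mM; the addition at 20 °C, then warmed to 40 °C; the feed brings no volume worth counting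

    E ⇌ D (K1 = 2.6, k1 = 0.0896 /s, Ea1 = 72.0 kJ/mol, ΔH1 = −30.0 kJ/mol)
    2 L → L2 (k2 = 11.9 /M/s, Ea2 = 36.0 kJ/mol)
    L + G → E + Z (k3 = 0.0560 /M/s, Ea3 = 43.0 kJ/mol)
    L + G + Z → E + 2 Z (k4 = 12100 /M²/s, Ea4 = 16.0 kJ/mol)
    (constants at 40 °C)

- in percentages every species weighs as the L in it: one L2 counts as two
- where a step has two of a species, its rate is k times that concentration squared, and two are used at each turn
- all constants are for 40 °C and move with temperature by the activation energies and enthalpies

* the best flask by share of E in E plus D; "all alike" if 1.5 percentage points covers them all (Sunday's / Thursday's / Saturday's / Monday's / all alike)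
* share of E in E plus D at the end, Sunday's
* share of E in E plus D at the end, Thursday's
* share of E in E plus D at the end, Saturday's
* share of E in E plus D at the end, Monday's

I followed one L in Thursday's from the start. It met another L at 0.119 /s and met G at 1.400 × 10⁻⁴ /s, so it went to L2, and on that step's second-order curve [L] stood at 0.614 mM at 1.0 min.

Each turn with G makes one E and one Z, so [Z] equals E plus D. Z also speeds its own making (autocatalysis). Let a and b be the constants 0.0560 /M/s and 12100 /M²/s of the plain and the Z-assisted step. With [G] held as charged:

seed a/b = 4.63 × 10⁻⁶ M; growth exponent b[G]∫[L]dt = 2.67; so [Z] = 6.19 × 10⁻⁵ M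

That uses 2.47% of G, so holding [G] was fair.

Next I followed one E. It turns to D and back, and τ = 8.06 s is its memory time (relaxation time), one over the sum of the two constants. This is shorter than the run. Old E therefore sits at the floor share 27.8%, and E made within the last τ stands above it:

f = τ × rate of making E / [Z] = τ(a/[Z] + b)[G][L] = 0.161

share = floor + f × (what the floor leaves) = 39.4%

Don't let Thursday's run past 1.0 min: f carries [L], which keeps falling, and the share sinks towards the floor. For Sunday's and Monday's, where L is fed, I expected more [L] at the end than in Thursday's, and most in Monday's.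

The forecast read 47% for Sunday's, 39% for Thursday's, 42.5% for Saturday's and 50% for Monday's, with Monday's best and “the slow feeds that keep L alive late” finishing highest.

The flasks gave 45.8% for Sunday's, 38.5% for Thursday's, 42.2% for Saturday's and 50.3% for Monday's, so Monday's was best.

At 1.00 min Monday's held [L] at 25.1% of the charge, [G] at 98.5% and [Z] at 3.80 × 10⁻⁵ M. The same lines gave f = 0.338 and a share of 52.2%, against the 50.3% it gave. The neighbour was Monday's with G cut to 6.3 × 10⁻⁴ M. It ended with [L] at 25.4% of the charge and [Z] at 3.09 × 10⁻⁶ M, so f = 0.194 and the reckoned share was 41.8%. That flask gave 44.7%.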